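How much product stands in each of the three flasks after 40 h, and which way does that amount go as the charge rises?

| flask | substrate | remark | time |
|---|---|---|---|
| grey | 0.035 M | run made earlier |  |
| amber | 0.15 M | run made earlier |  |
| Friday's | 0.025 M |  | 40 h |
| Saturday's | 0.050 M |  | 40 h |
| Wednesday's | 0.10 M |  | 40 h |

| run | time / h | product / % |
|---|---|---|
| grey | 5.00 | 19.5 |
| grey | 10.0 | 28.4 |
| grey | 15.0 | 34.4 |
| grey | 20.0 | 37.5 |
| grey | 25.0 | 39.7 |
| grey | 30.0 | 40.9 |
| amber | 2.00 | 30.5 |
| amber | 5.00 | 50.1 |
| amber | 10.0 | 61.3 |
| amber | 15.0 | 66.5 |
| amber | 20.0 | 68.3 |
| amber | 30.0 | 71.5 |

(readings scatter by 0.5 percentage points)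

- in percentages every species weighs as the substrate in it: one product counts as two
- "hardly changes" means that all values lie within two and a half points (for a concentration: within two and a half percent of the largest)

- [product] at the end for Friday's, Saturday's, Wednesday's, in this order
- the course of these numbers from the first flask to the last (falls all the way / rises, then falls / hardly changes / falls, then rises / rises all the way)

We begin with the plainest guess: two substrate pair to one product, with a steady rate constant. Integrating that rate in closed form, and reading the paired share from the percent figures, gives

paired share / unpaired share = time / pairing time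

pairing time = 1 / (pairing constant × charge)

The first readings give a pairing constant of 1.38 /M/h in the grey run and 1.46 /M/h in the amber run, though their charges differ by a factor of 4.29. A second-order start therefore stands as a reading, and we keep the mean, 1.42 /M/h. With it we reckon 28.1 h as the pairing time of Friday's flask, the second-order half-life of substrate by pairing.

The objection comes from the late readings. At 30.0 h the grey run should stand at 59.9%, and it reads 40.9%. The amber run should stand at 86.5%, and it reads 71.5%. The steady clock fails, so we ask how many hours of steady pairing each last reading is worth: 13.9 h for grey and 11.7 h for amber.

These two differ, and the grey readings still rose by 1.2 percentage points over the last 5.00 h, against a scatter of 0.5 points in each reading. We expect their mean, 12.8 h, to read somewhat low at the asked time, but we commit to it: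

Friday's: 0.00392 M

Saturday's: 0.0119 M

Wednesday's: 0.0323 M

Our amounts rise with the charge.

The forecast gives 0.0044 M, 0.0127 M and 0.0325 M, course rises all the way, higher than ours for Friday's flask. Its ground is that “the stall looks mainly like the rate dying away”.

The flasks give 0.00456 M, 0.0129 M and 0.0331 M, course rises all the way.

    2 substrate → product (k = 0.0133 /M/min)
    substrate ⇌ dormant form (K = 2.10, k = 5.78 × 10⁻⁴ /min)

In Friday's flask the half-life of substrate by the forward rate of the path to dormant form is 20 h, shorter than our pairing time of 28.1 h, and that forward rate uses substrate 1.5 times as fast as pairing at 8.18 h and 3.8 times as fast at 40.0 h, when that flask holds 40.7% dormant form against 36.5% product. Our pairing time for Wednesday's flask, 7.02 h, is shorter than the same forward half-life of 20.0 h, and at 40.0 h that flask holds 23.3% dormant form against 66.3% product.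

All runs are calculated for substances that don't exist; noise was put on by code.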